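## Structural features

Marchantin C (18) is an achiral, 18-membered macrocyclic bis(bibenzyl) built from four benzene rings. Ring A is a para-phenylene, ring B a 1,2,3-trisubstituted phenol (chain at C1, aryloxy oxygen at C2, hydroxyl at C3), ring C a meta-phenylene, and ring D a 1,2,4-trisubstituted phenol (hydroxyl at C1, aryloxy oxygen at C2, chain at C4). The rings are joined in the order D–O–A–CH2CH2–B–O–C–CH2CH2–D, that is by two diaryl ether oxygens and two ethylene bridges. There is no stereocentre and no configurationally stable axis, so no stereocentres stand next to each other and nothing stereochemical has to be set. The fragile groups are the two free phenols, both on electron-rich oxygenated rings and sensitive to oxidants and electrophiles, so they are best unveiled last. The D–O–A ether is easy, because ring A can carry a para acceptor that later becomes the benzylic carbon of its bridge. The real difficulty is the B–O–C ether: its oxygen sits on ring B C2 between the C1 chain and the C3 oxygen, its partner carbon (ring C C1) belongs to an arene with no activating group in the target, and this region must also close the macrocycle. The key step exploits the fact that ring C C6, ortho to C1 and para to the chain-bearing C3, carries only hydrogen in the target: a nitro group placed there, with fluorine on C1, makes C1 a strong SNAr acceptor for the ring B C2 phenoxide and can afterwards be replaced by hydrogen.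

## Logic of the disconnections

18 to 17. The two phenolic O–H groups are traced back to O–CH3 bonds. Methyl ethers are the only masks that tolerate every earlier operation (carbonate bases, hydrobromide salts, diimide, BCl3 at low temperature, hydrogenation, nitrous acid). The gain is that no free phenol of rings B (C3) or D has to be carried. The demand is a final demethylation that leaves both diaryl ethers intact.

17 to 15 (through 16) to 14. The ring C C6–H bond is traced back to C6–N, first as the diazonium 16, then the amine 15, then the nitro compound 14. This places an electron acceptor ortho to ring C C1 exactly where the target has hydrogen. The demand is a clean hydrodeamination on a ring that carries an ortho aryloxy group.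

14 to 13. The ring C C1–O bond is cut. This single cut opens the 18-membered ring and converts the hindered, unactivated diaryl ether into an addition–elimination on a fluoronitroarene. The gain is an open chain whose four rings are joined by robust bonds only. The demand is ring closure in preference to chain growth, and a phenoxide with two ortho neighbours that still attacks.

13 to 12. The ring B C2 O–H is traced back to an O–CH2Ph bond. The phenol must stay masked while the fluoronitroarene is introduced under basic conditions, otherwise it would arylate intermolecularly. The demand is a debenzylation that spares methyl ethers, the nitro group and the C–F bond.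

12 to 11. Both CH2–CH2 bridges are traced back to CH=CH. The gain is that each bridge becomes the product of an olefination, and both are saturated in one operation. The demand is a reduction selective for C=C over nitro, C–F and O-benzyl.

11 to 9 + 10. The C=C between the ring D benzylic carbon and ring C is cut. Ring C arrives as an electrophilic aldehyde already carrying fluorine and nitro in the correct pattern, so no late nitration or fluorination is needed. The demand is an olefination base that does not displace the activated fluoride.

9 to 8, and 8 to 4 + 7. The C–P bond of 9 is traced back to the benzylic C–OH of 8, and the C=C between rings A and B is cut. This separates the ring B unit from the D–O–A unit. The formyl group of 7 must react while its benzylic alcohol waits, which is why 7 carries the two carbons at different oxidation levels.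

7 to 5 + 6. The ring A C–O bond is cut. The para-formyl group of 6 activates fluoride displacement and is also the carbon needed for the next olefination. The demand is that only the phenolic oxygen of 5, not its benzylic alcohol, is arylated.

4 to 3 to 2 to 1. The C–P bond, the benzylic C–OH (from C=O) and the O-benzyl bond are removed in turn. The gain is a commodity aldehyde that already holds the 1,2,3-pattern of ring B.

## Other disconnections considered

Alternative 1: The cut removes the C2–C3 and C1–C6 bonds of ring B, so that ring B is assembled from 3-methoxy-2-pyrone A1 and an internal aryl ynol ether A2, which already carries the ring C oxygen on one alkyne carbon and the ring A side chain on the other. The forward key step is thermal cycloaddition followed by decarboxylative aromatisation, giving the open-chain four-ring ether A3.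
- In its favour: the hindered oxygen never acts as a nucleophile, because the C2–O bond travels with the alkyne. The polarisation of the ynol ether (nucleophilic chain-bearing carbon to pyrone C6, oxygen-bearing carbon to pyrone C3) points to the required 1,2,3-pattern. No activating group has to be added and erased, which is a point on which this plan is better than the chosen one.
- Against it here: the 3-methoxy group makes the pyrone a poorer acceptor, the new C2–C3 bond joins two oxygen-bearing carbons, and an internal alkyne is likely to need temperatures at which aryl alkynyl ethers can rearrange. A2 itself needs a multistep synthesis with strong base.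
- Comparison: A3 is still acyclic, so the macrocycle must then be closed at the D–O–A ether by a copper-mediated Ullmann coupling of an unactivated aryl bromide. That closure is mechanistically less dependable than SNAr on a fluoronitroarene. Acetal cleavage, Ullmann closure and demethylation follow A3, so the number of steps after the key step equals that of the chosen plan and the way to A2 is longer.

Alternative 2: The cut removes the C2–C3 and C5–C6 bonds of ring D. The seco compound A4 carries an aryloxyacetone on ring A and a 2-substituted 3-(dimethylamino)acrolein at the end of the ring C chain. KOt-Bu in dilute THF followed by acetic acid is meant to condense the two ketone α-carbons with the two electrophilic termini of the aminoacrolein, aromatise by loss of dimethylamine and water, and so form ring D and the macrocycle at once, giving A5.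
- In its favour: regiochemistry is not an issue, because either pairing of termini leads to the same benzene ring. The ring D phenol appears unprotected, and only one demethylation separates A5 from 18; this endgame is shorter than the chosen one and is the better of the two on that point.
- Against it here: a twofold intermolecular-type condensation has to win over aldol self-condensation of the ketone and over chain growth while closing an 18-membered ring, and there is no close analogy for a macrocyclising variant. The hindered B–O–C ether is not addressed and must still be made earlier by some activated or copper-mediated coupling. A4 holds two sensitive termini that need several steps of their own.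
- Comparison: the chosen plan closes the ring with a single, well-understood bond-forming event and solves the hindered ether in the same step. Alternative 2 is equal in convergence but carries more mechanistic uncertainty in the key step and a longer route to its precursor.

Alternative 3: The cut is the ring D C2–O bond. The seco bis-phenol A6 contains a 2,6-dibromophenol (ring D) and a 2,6-dichlorophenol (ring A). Tl(NO3)3 in methanol is meant to oxidise the more electron-rich dibromophenol, the ring A oxygen is meant to attack a bromine-bearing ortho carbon, and zinc work-up to rearomatise, giving A7.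
- In its favour: it follows the presumed biosynthetic phenol coupling. The halogens block the competing positions and differentiate the two phenols, and the ring D phenol needs no protecting group. After A7 one hydrodehalogenation and one demethylation reach 18, one step fewer than the chosen endgame, which is a point in its favour.
- Against it here: the thallium salt is acutely toxic, which conflicts with the aim of a safe route. Four halogen atoms have to be installed selectively on two different rings and three removed again. The hindered B–O–C ether is again left to an earlier, separate solution.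
- Comparison: the chosen plan uses one removable nitro group and a metal-free closure under mild base. Alternative 3 is comparable in ring-closing logic (one C–O bond closes the 18-membered ring) but is worse on reagent hazard and on the length of the route to A6.

Key step: step 10

Remark: the two Wittig steps are expected to give E/Z mixtures, so 8, 9 and 11 are drawn without alkene geometry; both isomers converge in step 8. The activator pattern (fluorine on ring C C1, nitro on C6) corresponds to a 3-fluoro-4-nitrophenyl unit on the chain and is used consistently.

## Route

Step 1
Reactants: 1 2-hydroxy-3-methoxybenzaldehyde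
Product: 2 2-(benzyloxy)-3-methoxybenzaldehyde
Conditions: BnBr, K2CO3, DMF, rt → 50 °C
Reagents that add atoms: benzyl bromide, BrCc1ccccc1
Why: Williamson etherification of the phenoxide (SN2 at the benzylic bromide). Benzyl is chosen because it survives carbonate, hydrobromide salts and diimide and is later removed by BCl3 at low temperature without touching methyl ethers, nitro or C–F.

Step 2
Reactants: 2 2-(benzyloxy)-3-methoxybenzaldehyde
Product: 3 [2-(benzyloxy)-3-methoxyphenyl]methanol
Conditions: NaBH4, MeOH–THF, 0 °C
Reagents that add atoms: none
Why: Borohydride reduction of an aromatic aldehyde to the benzylic alcohol; no other reducible group is present.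

Step 3
Reactants: 3 [2-(benzyloxy)-3-methoxyphenyl]methanol
Product: 4 {[2-(benzyloxy)-3-methoxyphenyl]methyl}triphenylphosphonium bromide
Conditions: PPh3·HBr, MeCN, reflux
Reagents that add atoms: triphenylphosphine hydrobromide, [Br-].c1ccc(cc1)[PH+](c1ccccc1)c1ccccc1
Why: Acid-promoted substitution of an alkoxy-activated benzylic alcohol by triphenylphosphine gives the Wittig salt directly in one operation; the aryl benzyl ether is not cleaved by this weakly acidic salt.

Step 4
Reactants: 5 3-hydroxy-4-methoxybenzyl alcohol; 6 4-fluorobenzaldehyde
Product: 7 4-[5-(hydroxymethyl)-2-methoxyphenoxy]benzaldehyde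
Conditions: K2CO3, DMF, 120 °C
Reagents that add atoms: none
Why: Intermolecular SNAr in which the para-formyl group activates fluoride displacement. Carbonate ionises only the phenol, so the benzylic alcohol stays free, and the product holds an aldehyde on ring A and an alcohol on ring D for two successive olefinations.

Step 5
Reactants: 4 {[2-(benzyloxy)-3-methoxyphenyl]methyl}triphenylphosphonium bromide; 7 4-[5-(hydroxymethyl)-2-methoxyphenoxy]benzaldehyde
Product: 8 [3-(4-{2-[2-(benzyloxy)-3-methoxyphenyl]ethenyl}phenoxy)-4-methoxyphenyl]methanol (E/Z mixture)
Conditions: K2CO3, 18-crown-6 (cat.), CH2Cl2, reflux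
Reagents that add atoms: none
Why: Wittig olefination with a semi-stabilised benzylic ylide generated under solid–liquid phase-transfer conditions, which tolerate the free benzylic alcohol; the alkene geometry is irrelevant because the bond is saturated later.

Step 6
Reactants: 8 [3-(4-{2-[2-(benzyloxy)-3-methoxyphenyl]ethenyl}phenoxy)-4-methoxyphenyl]methanol
Product: 9 {[3-(4-{2-[2-(benzyloxy)-3-methoxyphenyl]ethenyl}phenoxy)-4-methoxyphenyl]methyl}triphenylphosphonium bromide (E/Z mixture)
Conditions: PPh3·HBr, MeCN, 50 °C → reflux
Reagents that add atoms: triphenylphosphine hydrobromide, [Br-].c1ccc(cc1)[PH+](c1ccccc1)c1ccccc1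
Why: Same direct salt formation as step 3; the ring D alcohol is para to methoxy and ionises easily, so mild heating should suffice and the stilbene should survive.

Step 7
Reactants: 9 {[3-(4-{2-[2-(benzyloxy)-3-methoxyphenyl]ethenyl}phenoxy)-4-methoxyphenyl]methyl}triphenylphosphonium bromide; 10 3-fluoro-4-nitrobenzaldehyde
Product: 11 2-(benzyloxy)-1-[2-(4-{5-[2-(3-fluoro-4-nitrophenyl)ethenyl]-2-methoxyphenoxy}phenyl)ethenyl]-3-methoxybenzene (mixture of alkene isomers)
Conditions: K2CO3, 18-crown-6 (cat.), CH2Cl2, rt
Reagents that add atoms: none
Why: Wittig olefination of an electron-poor aldehyde, which the ylide attacks much faster than the activated arene. Solid carbonate in CH2Cl2 provides no nucleophile able to displace the fluoride, and the ring B oxygen is benzylated so it cannot arylate.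

Step 8
Reactants: 11 2-(benzyloxy)-1-[2-(4-{5-[2-(3-fluoro-4-nitrophenyl)ethenyl]-2-methoxyphenoxy}phenyl)ethenyl]-3-methoxybenzene
Product: 12 2-(benzyloxy)-1-[2-(4-{5-[2-(3-fluoro-4-nitrophenyl)ethyl]-2-methoxyphenoxy}phenyl)ethyl]-3-methoxybenzene
Conditions: TsNHNH2 (excess, portionwise), NaOAc, DME–H2O, reflux
Reagents that add atoms: none
Why: Diimide generated in situ transfers two hydrogens in a concerted syn fashion to nonpolar C=C bonds only, so both stilbenes of either geometry are saturated in one operation while nitro, C–F and the benzyl ether are left alone.

Step 9
Reactants: 12 2-(benzyloxy)-1-[2-(4-{5-[2-(3-fluoro-4-nitrophenyl)ethyl]-2-methoxyphenoxy}phenyl)ethyl]-3-methoxybenzene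
Product: 13 2-[2-(4-{5-[2-(3-fluoro-4-nitrophenyl)ethyl]-2-methoxyphenoxy}phenyl)ethyl]-6-methoxyphenol (seco fluoronitroarene with free ring B C2 phenol)
Conditions: BCl3, C6HMe5, CH2Cl2, −78 °C; then MeOH, H2O
Reagents that add atoms: none
Why: Lewis-acid cleavage of the aryl benzyl ether, with pentamethylbenzene trapping the benzyl cation by Friedel–Crafts alkylation so that it cannot alkylate rings B or D; aryl methyl ethers, nitro and C–F are inert at this temperature.

Step 10
Reactants: 13 2-[2-(4-{5-[2-(3-fluoro-4-nitrophenyl)ethyl]-2-methoxyphenoxy}phenyl)ethyl]-6-methoxyphenol
Product: 14 ring C nitro marchantin C dimethyl ether (nitro on ring C C6, ortho to the new ether oxygen and para to the chain)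
Conditions: K2CO3, 4 Å MS, degassed DMF (0.003 M, slow addition of 13), rt → 45 °C
Reagents that add atoms: none
Why: K2CO3 ionises the only acidic group of 13, the ring B C2 phenol, and the phenoxide adds to ring C C1, the single carbon that bears fluorine ortho to nitro, giving a Meisenheimer adduct whose charge is delocalised onto the nitro oxygens; loss of fluoride restores aromaticity and forms the ring C C1–O bond. The closest known reaction type is the intramolecular SNAr cycloetherification of ortho-fluoronitroarenes by phenoxides, an established metal-free way to close macrocyclic diaryl ethers. The 18-membered ring is closed by this one carbon–oxygen bond in an end-to-end macrocyclisation of a chain whose two ethylene bridges are already saturated and flexible enough to bring the termini together. No stereocentre is formed and no configurationally stable atropisomer is expected for a ring of this size. Because addition to a fluoronitroarene proceeds at or slightly above room temperature through a compact transition state, the two ortho neighbours of the phenoxide should slow the step but not stop it. Two selectivities are needed: ring closure over oligomerisation, secured by high dilution with slow addition and by the presence of exactly one phenoxide and one activated fluoride in 13, and O-arylation over chemistry at the benzylic CH2 para to nitro, secured by the mild carbonate base and exclusion of oxygen. The methyl ethers are the only other oxygens and cannot act as nucleophiles.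

Step 11
Reactants: 14 ring C nitro marchantin C dimethyl ether
Product: 15 ring C amino marchantin C dimethyl ether
Conditions: H2 (1 atm), 10% Pd/C, EtOAc–EtOH, rt
Reagents that add atoms: none
Why: Catalytic hydrogenation of a nitroarene to the aniline; the molecule contains no halogen, benzylic C–O bond or alkene that could be reduced alongside.

Step 12
Reactants: 15 ring C amino marchantin C dimethyl ether
Product: 17 marchantin C dimethyl ether, via ring C diazonium chloride 16 (not isolated)
Conditions: NaNO2, aq. HCl, THF, 0 °C; then 50% aq. H3PO2, 0 °C → rt
Reagents that add atoms: none
Why: Diazotisation followed in the same flask by hydrodediazoniation, in which hypophosphorous acid transfers a hydrogen atom to the aryl radical in a chain process; the diazonium salt is never isolated, which keeps the step safe.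

Step 13
Reactants: 17 marchantin C dimethyl ether
Product: 18 marchantin C
Conditions: BBr3, CH2Cl2, −78 °C → rt; then H2O
Reagents that add atoms: none
Why: BBr3 demethylation, in which boron coordinates each methoxy oxygen and bromide attacks the methyl carbon; the diaryl ethers are inert because bromide cannot attack an aryl carbon, and both phenols are released together in the last step.

## Compound list

1 | 2-hydroxy-3-methoxybenzaldehyde | COc1cccc(C=O)c1O | starting material
2 | 2-(benzyloxy)-3-methoxybenzaldehyde | COc1cccc(C=O)c1OCc1ccccc1 | intermediate
3 | [2-(benzyloxy)-3-methoxyphenyl]methanol | COc1cccc(CO)c1OCc1ccccc1 | intermediate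
4 | {[2-(benzyloxy)-3-methoxyphenyl]methyl}triphenylphosphonium bromide | COc1cccc(C[P+](c2ccccc2)(c2ccccc2)c2ccccc2)c1OCc1ccccc1.[Br-] | intermediate
5 | 3-hydroxy-4-methoxybenzyl alcohol | COc1ccc(CO)cc1O | starting material
6 | 4-fluorobenzaldehyde | O=Cc1ccc(F)cc1 | starting material
7 | 4-[5-(hydroxymethyl)-2-methoxyphenoxy]benzaldehyde | COc1ccc(CO)cc1Oc1ccc(C=O)cc1 | intermediate
8 | [3-(4-{2-[2-(benzyloxy)-3-methoxyphenyl]ethenyl}phenoxy)-4-methoxyphenyl]methanol, E/Z mixture | COc1ccc(CO)cc1Oc1ccc(C=Cc2cccc(OC)c2OCc2ccccc2)cc1 | intermediate
9 | {[3-(4-{2-[2-(benzyloxy)-3-methoxyphenyl]ethenyl}phenoxy)-4-methoxyphenyl]methyl}triphenylphosphonium bromide, E/Z mixture | COc1ccc(C[P+](c2ccccc2)(c2ccccc2)c2ccccc2)cc1Oc1ccc(C=Cc2cccc(OC)c2OCc2ccccc2)cc1.[Br-] | intermediate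
10 | 3-fluoro-4-nitrobenzaldehyde | O=Cc1ccc([N+](=O)[O-])c(F)c1 | starting material
11 | 2-(benzyloxy)-1-[2-(4-{5-[2-(3-fluoro-4-nitrophenyl)ethenyl]-2-methoxyphenoxy}phenyl)ethenyl]-3-methoxybenzene, mixture of alkene isomers | COc1ccc(C=Cc2ccc([N+](=O)[O-])c(F)c2)cc1Oc1ccc(C=Cc2cccc(OC)c2OCc2ccccc2)cc1 | intermediate
12 | 2-(benzyloxy)-1-[2-(4-{5-[2-(3-fluoro-4-nitrophenyl)ethyl]-2-methoxyphenoxy}phenyl)ethyl]-3-methoxybenzene | COc1ccc(CCc2ccc([N+](=O)[O-])c(F)c2)cc1Oc1ccc(CCc2cccc(OC)c2OCc2ccccc2)cc1 | intermediate
13 | 2-[2-(4-{5-[2-(3-fluoro-4-nitrophenyl)ethyl]-2-methoxyphenoxy}phenyl)ethyl]-6-methoxyphenol (precursor of the key step) | COc1ccc(CCc2ccc([N+](=O)[O-])c(F)c2)cc1Oc1ccc(CCc2cccc(OC)c2O)cc1 | intermediate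
14 | ring C nitro marchantin C dimethyl ether (product of the key step) | COc1ccc2cc1Oc1ccc(cc1)CCc1cccc(OC)c1Oc1cc(ccc1[N+](=O)[O-])CC2 | intermediate
15 | ring C amino marchantin C dimethyl ether | COc1ccc2cc1Oc1ccc(cc1)CCc1cccc(OC)c1Oc1cc(ccc1N)CC2 | intermediate
16 | ring C diazonium chloride of marchantin C dimethyl ether (not isolated) | COc1ccc2cc1Oc1ccc(cc1)CCc1cccc(OC)c1Oc1cc(ccc1[N+]#N)CC2.[Cl-] | intermediate
17 | marchantin C dimethyl ether | COc1ccc2cc1Oc1ccc(cc1)CCc1cccc(OC)c1Oc1cccc(c1)CC2 | intermediate
18 | marchantin C | Oc1ccc2cc1Oc1ccc(cc1)CCc1cccc(O)c1Oc1cccc(c1)CC2 | target

## Step count and least certain steps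

Total step count: 13. Longest linear sequence: 12 steps (from 1 through steps 1–3 and 5–13). Step 4 (5 + 6 to 7) is a one-step side branch and 10 enters at step 7.

Step 10 (key step). The phenoxide is flanked on both sides and reacts slowly, so intermolecular etherification leading to chain growth may overtake ring closure; base-induced deprotonation and oxidation at the benzylic carbon para to nitro may also consume material. The fallback moves the ring-closing event from the C–O bond to the ring D–ring C bridge and sets out from 8.
- Hydrogenation of 8 (H2, Pd/C, EtOAc) saturates the alkene and removes the benzyl group to give 2-(2-{4-[5-(hydroxymethyl)-2-methoxyphenoxy]phenyl}ethyl)-6-methoxyphenol F1.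
- The phenol of F1 is arylated intermolecularly by 10 (K2CO3, DMF, rt; fluoride activated by both ortho nitro and para formyl, no dilution needed) to give the diaryl ether aldehyde F2.
- PPh3·HBr in MeCN converts the ring D alcohol of F2 into the phosphonium salt F3.
- An intramolecular Wittig reaction of F3 (K2CO3, 18-crown-6, CH2Cl2, high dilution) closes the macrocyclic nitrostilbene F4.
- Hydrogenation of F4 (H2, Pd/C) reduces the ring alkene and the nitro group together and comes back to the route at 15.

Step 8. During the long heating needed to saturate two stilbenes, the activated fluoride may be displaced by the sulfonyl hydrazide or by the sulfinate released from it, and reduction of the E isomers may stall. The fallback builds the ring D–ring C bridge already saturated, so no alkene is reduced next to the fluoronitroarene, and sets out from 8.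
- Diimide reduction of 8 (TsNHNH2, NaOAc; no activated fluoride is present at this stage) gives the saturated benzylic alcohol F5.
- MnO2 in CH2Cl2 oxidises F5 to the aldehyde F6.
- Wittig methylenation of F6 (MePPh3Br, KOt-Bu, THF) gives the styrene F7.
- Hydroboration of F7 with 9-BBN gives the alkylborane F8, used without isolation.
- B-alkyl Suzuki–Miyaura coupling of F8 with purchased 4-bromo-2-fluoro-1-nitrobenzene F9 (Pd(dppf)Cl2, K3PO4, DMF–THF, 50 °C) comes back to the route at 12.

Step 6. Hydrogen bromide may add to the electron-rich stilbene or start cationic oligomerisation, and part of the benzyl ether may be lost under the acidic salt at reflux. The fallback inverts the polarity of the second olefination and sets out from 8.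
- MnO2 in CH2Cl2 oxidises 8 to the stilbene aldehyde F10 under neutral conditions.
- Purchased 4-(bromomethyl)-2-fluoro-1-nitrobenzene F11 is heated with PPh3 in toluene to give (3-fluoro-4-nitrobenzyl)triphenylphosphonium bromide F12.
- Wittig reaction of F12 with F10 (K2CO3, 18-crown-6, CH2Cl2) comes back to the route at 11.

Step 12. The aryl radical or cation formed next to the diaryl ether oxygen may attack the neighbouring ring B (Pschorr-type ring closure to a dibenzofuran), and capture by water may compete with hydrogen transfer. The fallback removes the nitro group without any diazonium stage and sets out from 14: palladium-catalysed reductive denitration (Pd(acac)2, BrettPhos, K3PO4, 2-propanol, 1,4-dioxane, 130 °C) replaces C–NO2 by C–H. This is a known reaction type: oxidative addition of the C–NO2 bond to zerovalent palladium, exchange for 2-propoxide, β-hydride elimination and reductive elimination. It comes back to the route at 17, replaces steps 11 and 12, and makes no new compound.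

## Further compounds

F1 | step 10 | 2-(2-{4-[5-(hydroxymethyl)-2-methoxyphenoxy]phenyl}ethyl)-6-methoxyphenol | COc1ccc(CO)cc1Oc1ccc(CCc2cccc(OC)c2O)cc1
F2 | step 10 | 3-[2-(2-{4-[5-(hydroxymethyl)-2-methoxyphenoxy]phenyl}ethyl)-6-methoxyphenoxy]-4-nitrobenzaldehyde | COc1ccc(CO)cc1Oc1ccc(CCc2cccc(OC)c2Oc2cc(C=O)ccc2[N+](=O)[O-])cc1
F3 | step 10 | {[3-(4-{2-[2-(5-formyl-2-nitrophenoxy)-3-methoxyphenyl]ethyl}phenoxy)-4-methoxyphenyl]methyl}triphenylphosphonium bromide | COc1ccc(C[P+](c2ccccc2)(c2ccccc2)c2ccccc2)cc1Oc1ccc(CCc2cccc(OC)c2Oc2cc(C=O)ccc2[N+](=O)[O-])cc1.[Br-]
F4 | step 10 | macrocyclic ring C nitro stilbene (ring D–ring C bridge as CH=CH) of marchantin C dimethyl ether | COc1ccc2cc1Oc1ccc(cc1)CCc1cccc(OC)c1Oc1cc(ccc1[N+](=O)[O-])C=C2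
F5 | step 8 | [3-(4-{2-[2-(benzyloxy)-3-methoxyphenyl]ethyl}phenoxy)-4-methoxyphenyl]methanol | COc1ccc(CO)cc1Oc1ccc(CCc2cccc(OC)c2OCc2ccccc2)cc1
F6 | step 8 | 3-(4-{2-[2-(benzyloxy)-3-methoxyphenyl]ethyl}phenoxy)-4-methoxybenzaldehyde | COc1ccc(C=O)cc1Oc1ccc(CCc2cccc(OC)c2OCc2ccccc2)cc1
F7 | step 8 | 2-(benzyloxy)-1-{2-[4-(5-ethenyl-2-methoxyphenoxy)phenyl]ethyl}-3-methoxybenzene | COc1ccc(C=C)cc1Oc1ccc(CCc2cccc(OC)c2OCc2ccccc2)cc1
F8 | step 8 | B-alkyl-9-borabicyclo[3.3.1]nonane adduct of F7 (boron on the terminal carbon) | COc1ccc(CCB2C3CCCC2CCC3)cc1Oc1ccc(CCc2cccc(OC)c2OCc2ccccc2)cc1
F9 | step 8 | 4-bromo-2-fluoro-1-nitrobenzene | [O-][N+](=O)c1ccc(Br)cc1F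
F10 | step 6 | 3-(4-{2-[2-(benzyloxy)-3-methoxyphenyl]ethenyl}phenoxy)-4-methoxybenzaldehyde, E/Z mixture | COc1ccc(C=O)cc1Oc1ccc(C=Cc2cccc(OC)c2OCc2ccccc2)cc1
F11 | step 6 | 4-(bromomethyl)-2-fluoro-1-nitrobenzene | [O-][N+](=O)c1ccc(CBr)cc1F
F12 | step 6 | (3-fluoro-4-nitrobenzyl)triphenylphosphonium bromide | [O-][N+](=O)c1ccc(C[P+](c2ccccc2)(c2ccccc2)c2ccccc2)cc1F.[Br-]
F0 | step 12 | none | none
A1 | alternative 1 | 3-methoxy-2H-pyran-2-one | COc1cccoc1=O
A2 | alternative 1 | internal aryl ynol ether carrying ring C, ring D and the ring A side chain | COCOc1cc(CCc2cccc(OC#CCCc3ccc(Br)cc3)c2)ccc1OC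
A3 | alternative 1 | open-chain four-ring ether with ring B complete | COCOc1cc(CCc2cccc(Oc3c(OC)cccc3CCc3ccc(Br)cc3)c2)ccc1OC
A4 | alternative 2 | seco aryloxyacetone with 2-substituted 3-(dimethylamino)acrolein terminus | CC(=O)COc1ccc(CCc2cccc(OC)c2Oc2cccc(CCC(C=O)=CN(C)C)c2)cc1
A5 | alternative 2 | marchantin C ring B methyl ether | Oc1ccc2cc1Oc1ccc(cc1)CCc1cccc(OC)c1Oc1cccc(c1)CC2
A6 | alternative 3 | seco bis-phenol with ring D dibromophenol and ring A dichlorophenol | Oc1c(Br)cc(CCc2cccc(Oc3c(OC)cccc3CCc3cc(Cl)c(O)c(Cl)c3)c2)cc1Br
A7 | alternative 3 | trihalogenated marchantin C ring B methyl ether | Oc1c(Br)cc2cc1Oc1c(Cl)cc(cc1Cl)CCc1cccc(OC)c1Oc1cccc(c1)CC2
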